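Names use the indane numbering of the target throughout: C1 bears the 4-hydroxyphenyl group, C2 the 3,5-dioxygenated phenyl group, C3 the side chain with carbinol carbon C8, and ring A is C3a–C7a with oxygens on C5 and C7.

## Structural features

The target is a 1,2,3-trisubstituted indane of the resveratrol-dimer type. Its five-membered ring C1–C2–C3–C3a–C7a is fused to the resorcinol ring A and carries a 4-hydroxyphenyl group on C1, a 3,5-dihydroxyphenyl group on C2 and a hydroxy(4-hydroxyphenyl)methyl group on C3. The three ring stereocentres are contiguous and all-trans (1R,2S,3R), and the exocyclic carbinol C8 (R) stands directly next to C3, so four adjacent stereocentres have to be controlled. Six free phenols make the compound sensitive to oxidation, and the C8 carbinol is the most fragile point: it is benzylic to a para-hydroxyphenyl ring, so acids ionise it to a quinone methide or benzylic cation that eliminates, epimerises or is captured by the resorcinol ring on C2. The real difficulty is therefore twofold: the all-trans triad in one absolute sense, and an endgame in which no Lewis or Brønsted acid meets an oxygen-bearing C8. The key step uses the 1,4-relation that ring A sets up between C1 (on C7a) and C3 (on C3a). C1 can be made electrophilic as the exocyclic terminus of a para-quinone methide and C3 nucleophilic as an ester enolate whose carbonyl carbon is C8. C2, with its aryl group, can then be inserted as a one-carbon sulfonium ylide unit that forms C1–C2 and C2–C3.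

## Logic of the disconnections

**20 to 19.** The six phenolic O–H bonds are traced back to O–Si bonds. The C8 carbinol survives neither the Lewis acids that cleave methyl ethers nor hydrogenolysis, so the last operation must be a neutral unmasking, and silyl ethers are the phenol masks that fluoride removes without acid. The skeleton is not simplified, but the fragile function appears only in the final flask. The forward step needs buffered fluoride, low temperature and exclusion of air.

**19 to 18.** The C8–H bond is cut, leading back to the aryl ketone. The ketone is the robust oxidation level at C8, and it allows C8 to be set by reagent control next to the existing C3 centre. One stereocentre is removed. The forward reduction must deliver hydride to one face regardless of the bias of C3.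

**18 to 15 and 17 (17 from 16).** The C8–aryl bond is cut. This removes the sixth aromatic ring and leaves an acyl donor on C3, so the route becomes convergent. The forward step must stop at mono-addition and must add faster than it deprotonates C3.

**15 to 14.** The C8–N bond is cut back to the methyl ester. This is a functional-group change only. It demands aminolysis of a hindered ester without loss of the silyl ethers.

**14 to 13 to 12 to 11.** The five O–Si bonds go back to O–H, four of these to O–CH3, and the two aryl C–H bonds flanking the C1-phenol go back to C–C(CH3)3. This protecting-group exchange is placed here on purpose: both Lewis-acid dealkylations are done while C8 is still an ester carbon. The gain is that the methyl ethers and the tert-butyl groups, which the earlier chemistry needs, never coexist with a benzylic C8–O bond. The demand is that the ester and the C1–aryl bond survive the Lewis acids.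

**11 to 5 and 9 (through 10).** C1–C2 and C2–C3 are cut. This opens the five-membered ring, removes all three ring stereocentres and leaves an achiral quinone methide and a one-carbon ylide. C2 is the natural point of insertion because its two neighbours are an electrophilic and a nucleophilic carbon held 1,4 on ring A. The forward step must add the ylide before any enolate exists, must pass through the trans cyclopropane 10, and must open 10 at C2 with the tethered enolate.

**9 to 8 to 6 and 7.** The ylide C–H and then the benzylic C–S bond are cut. This separates the achiral benzyl unit from the recoverable chiral sulfide. It demands clean S-alkylation at one lone pair and a non-nucleophilic counter-ion.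

**5 to 2 and 3 (through 4).** The exocyclic C1=C bond to the dienone ring is cut. This gives an aldehyde and a phenol whose para position is the only free site. It demands a condensation that tolerates a doubly ortho-substituted aldehyde and the ester.

**2 to 1.** The C7a–C1 bond (the formyl group) is cut. The position ortho to the side chain is activated by both methoxy groups, so the forward step only needs regiocontrol against the position between the methoxy groups.

## Other disconnections considered

**Alternative 1:** The cut is C7–C7a and C3a–C4, so ring A is built last on a preformed five-membered ring.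
- **Forward key step.** trans-2-Bromo-5-(3,5-dimethoxyphenyl)-4-[(tert-butyldimethylsilyloxy)(4-methoxyphenyl)methyl]cyclopent-2-enone (A1) would react with 1-methoxy-1,3-bis(trimethylsilyloxy)buta-1,3-diene (A2) in a Diels–Alder reaction. The CH2 terminus of A2 bonds to the enone β-carbon (C3a) and the acetal terminus to the bromine-bearing carbon (C7a). Dehydrobromination and loss of the methoxy group then aromatise the adduct to the 5,7-dihydroxyindan-1-one A3.
- **In favour.** The regiochemistry follows the polarity of the partners. Ring A arrives with free hydroxyls. The C2/C3 trans relation is thermodynamic, because C2 is α to the ketone.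
- **Against.** A1 must already hold C2, C3 and C8 as one stereoisomer. Its C3 hydrogen is vinylogously acidic, so epimerisation and β-elimination of the C8 silyloxy group threaten it. After the key step C1 is a ketone. The aryl group must then come by addition and deoxygenation, where hydride delivery anti to the C2 aryl group would give the cis C1/C2 relation, and the acid needed endangers the C8 ether. Three methyl ethers would still have to be cleaved with the C8 oxygen in place.
- **Comparison.** On structure it builds the aromatic ring where the chosen plan builds the carbocycle. It is the better plan on protecting groups: no tert-butyl groups, and ring A needs no demethylation. On mechanism it is a dependable pericyclic step but creates no stereocentre, whereas the chosen step creates three. On step economy it is longer, because A1 needs its own asymmetric synthesis and C1 needs further operations.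

**Alternative 2:** The cut is C2–aryl and C1–aryl.
- **Forward key step.** Under visible light the photocatalyst A6 would reduce 3,5-dimethoxybenzenediazonium tetrafluoroborate (A5); A6 is the complex [Ru(bpy)3]Cl2. The aryl radical adds to C2 of the 3-substituted 5,7-dimethoxyindene A4 (C1=C2 double bond), anti to the side chain. The oxidised form of A6 then takes an electron from the C1 radical, which gives a cation stabilised by the ortho and para methoxy groups of ring A, and anisole (A7) attacks it through its para carbon to give A8. A8 carries six O-methyl groups and is therefore the C8 silyl ether of the target hexamethyl ether.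
- **In favour.** Two aryl–carbon bonds and two stereocentres are made in one three-component operation from simple arenes. On convergence this is the better plan. The trans,trans outcome by anti approach equals what the chosen step aims for.
- **Against.** The C3 hydrogen of A4 is benzylic and allylic, so double-bond migration would racemise C3. The cationic stage and the strong acid released from the tetrafluoroborate counter-ion put the anisyl-flanked C8 silyl ether at risk. A5 can azo-couple with ring A, and A7 can react ortho. Arene capture after radical–polar crossover is the least established of the four key steps, and it depends on A6 oxidising the C1 radical before that radical dimerises or abstracts hydrogen. Six methyl ethers would remain to be cleaved beside the C8 oxygen.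
- **Comparison.** On structure no ring is formed and A4 must already contain the indane and two stereocentres. On mechanism control is by substrate only, against reagent control in the chosen plan. On step economy the key step itself is superior, but the asymmetric synthesis of A4 and the endgame cancel that gain.

**Alternative 3:** The cut is C3–C3a and C8–aryl.
- **Forward key step.** 4-Methoxyphenyllithium (A10) would add to boron of the acyclic (E)-alkenyl pinacol boronate aryl triflate A9. Zerovalent palladium is formed in the flask from the palladium source A11 and a chiral bisphosphine; A11 is Pd(OAc)2. The zerovalent palladium inserts into the C3a–O bond of the triflate. The arylpalladium species then induces 1,2-migration of the anisyl group from boron to C8 while C3 bonds to C3a, giving A12. A12 is the C8 pinacol boronate of the indane hexamethyl ether.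
- **In favour.** C3 and C8 are set together, and their relation follows stereospecifically from the alkene geometry. On this point it is better than the chosen plan, which needs a separate reduction for C8. The C–B bond can be oxidised to C–OH with retention and without acid.
- **Against.** A9 must already carry C1 and C2 as a single stereoisomer in an acyclic chain with no handle. The ring-closing mode of this coupling is not the usual intermolecular case, and the catalyst derived from A11 has to fix C3 relative to C1 and C2. A10 may attack the triflate. The anisyl-flanked benzylic boronate is prone to protodeboronation. A12 again has six methyl ethers beside a functionalised C8.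
- **Comparison.** On structure it closes the same ring through a different bond and sets two stereocentres where the chosen step sets three. On mechanism it uses a catalytic chiral ligand where the chosen plan uses a stoichiometric, recoverable chiral sulfide. On step economy it is longer, because of A9.

Key step: step 4

Assumption: sulfide 7 is written as its (1R,4R,5R) enantiomer. If the facial model of its benzylic ylide points to the opposite sense of induction, the (1S,4S,5S) sulfide is used and nothing else changes.

## Route

Step 1
Reactants: 1 methyl (3,5-dimethoxyphenyl)acetate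
Product: 2 methyl (2-formyl-3,5-dimethoxyphenyl)acetate
Conditions: POCl3, DMF, 0 → 60 °C; aq. NaOAc
Reagents that add atoms: N,N-dimethylformamide, CN(C)C=O; water, O
Why: Vilsmeier–Haack formylation; the position ortho to the side chain is para to one methoxy group and ortho to the other and is the usual site of attack in 3,5-dimethoxybenzyl systems, and any isomer formylated between the methoxy groups is removed by crystallisation.

Step 2
Reactants: 2 methyl (2-formyl-3,5-dimethoxyphenyl)acetate; 3 2,6-di-tert-butylphenol
Product: 5 methyl {2-[(3,5-di-tert-butyl-4-oxocyclohexa-2,5-dien-1-ylidene)methyl]-3,5-dimethoxyphenyl}acetate, via Mannich base 4 (not isolated)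
Conditions: piperidine, toluene, reflux (Dean–Stark); then Ac2O, reflux → rt
Reagents that add atoms: none
Why: Mannich-type condensation of the aldehyde, piperidine and the free para position of the phenol gives 4; N-acetylation and 1,6-elimination then give the para-quinone methide, which the tert-butyl groups stabilise (standard two-stage protocol for aryl para-quinone methides).

Step 3
Reactants: 6 3,5-dimethoxybenzyl bromide; 7 (1R,4R,5R)-4,7,7-trimethyl-6-thiabicyclo[3.2.1]octane (isothiocineole)
Product: 8 (1R,4R,5R)-6-(3,5-dimethoxybenzyl)-4,7,7-trimethyl-6-thiabicyclo[3.2.1]octan-6-ium trifluoromethanesulfonate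
Conditions: LiOTf, CH2Cl2/H2O, rt
Reagents that add atoms: lithium trifluoromethanesulfonate, [Li+].[O-]S(=O)(=O)C(F)(F)F
Why: SN2 S-alkylation of the sulfide at its more open (exo) lone pair by the benzylic bromide should give one sulfonium diastereomer; exchange of bromide for triflate in the two-phase mixture prevents dealkylation of the salt.

Step 4
Reactants: 8 (1R,4R,5R)-6-(3,5-dimethoxybenzyl)-4,7,7-trimethyl-6-thiabicyclo[3.2.1]octan-6-ium trifluoromethanesulfonate; 5 methyl {2-[(3,5-di-tert-butyl-4-oxocyclohexa-2,5-dien-1-ylidene)methyl]-3,5-dimethoxyphenyl}acetate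
Product: 11 methyl (1R,2S,3R)-1-(3,5-di-tert-butyl-4-hydroxyphenyl)-2-(3,5-dimethoxyphenyl)-5,7-dimethoxyindane-3-carboxylate, via sulfonium ylide 9 (not isolated), via spirocyclopropyl dienone 10 (not isolated)
Conditions: LiHMDS, THF, −78 °C; then 5, −78 → 0 °C; then Cs2CO3, DMF, 0 → 40 °C
Reagents that add atoms: none
Why: LiHMDS removes the benzylic sulfonium proton of 8, which is several pK units more acidic than the arylacetate CH2 of 5, and the carbon of ylide 9 adds to the exocyclic carbon C1 of 5 (1,6-addition) to give a phenolate betaine. With no base left to form the ester enolate, the betaine closes by 3-exo-tet attack of the phenolate para carbon on C2 with loss of sulfide 7, giving the trans-diaryl spirocyclopropyl dienone 10. Cs2CO3 is added only after 5 has been consumed: the C3 ester enolate then attacks C2 of 10 with inversion and breaks the C2–spiro bond, which forms C2–C3 and closes the five-membered ring in a 5-exo-tet sense (the breaking bond lies outside the new ring, while the cyclopropane bond C1–C2 ends up inside it), helped by benzylic activation at C2 and by rearomatisation of the departing phenolate. The closest known reaction types are the sulfonium ylide spirocyclopropanation of para-quinone methides, the nucleophilic ring opening of such spiro[2.5]octadienones with rearomatisation, and sulfur ylide [4+1] annulations of quinone methides that carry an ortho heteroatom nucleophile. C2 is set by the face of the ylide carbon that the bicyclic sulfide leaves open, C1 by the preference of the addition for the trans cyclopropane, so that an error at C1 shows up as a separable cis diastereomer and not as the enantiomer, and C3 by equilibration of the ester under the carbonate to the all-trans arrangement. C2 is inverted twice (closure to 10 and opening of 10), which is why the trans relation of 10 is carried into 11; a direct displacement of the sulfonium group by the enolate would invert C2 only once and would lead from the same betaine to the C1/C2 cis indane, so the enolate must not be present while the betaine exists. The same order of addition secures chemoselectivity, because the enolate of one molecule of 5 never meets the quinone methide of another, and the tether secures regioselectivity, because attack at C1 of 10 would need a four-membered ring.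

Step 5
Reactants: 11 methyl (1R,2S,3R)-1-(3,5-di-tert-butyl-4-hydroxyphenyl)-2-(3,5-dimethoxyphenyl)-5,7-dimethoxyindane-3-carboxylate
Product: 12 methyl (1R,2S,3R)-2-(3,5-dimethoxyphenyl)-1-(4-hydroxyphenyl)-5,7-dimethoxyindane-3-carboxylate
Conditions: AlCl3, toluene/MeNO2, rt → 50 °C
Reagents that add atoms: none
Why: Retro-Friedel–Crafts de-tert-butylation by ipso protonation ortho to the phenol, with the solvent toluene as acceptor of the tert-butyl cations; C8 is still an ester carbon, so nothing ionisable is present, and any partial O-demethylation is levelled in step 6.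

Step 6
Reactants: 12 methyl (1R,2S,3R)-2-(3,5-dimethoxyphenyl)-1-(4-hydroxyphenyl)-5,7-dimethoxyindane-3-carboxylate
Product: 13 methyl (1R,2S,3R)-2-(3,5-dihydroxyphenyl)-5,7-dihydroxy-1-(4-hydroxyphenyl)indane-3-carboxylate
Conditions: BBr3, CH2Cl2, −78 → 0 °C; MeOH, aq. NaHCO3
Reagents that add atoms: none
Why: BBr3 cleavage of the four aryl methyl ethers through aryloxyboron bromides; at or below 0 °C the methyl ester is expected to survive, and the all-trans arrangement is the thermodynamic one, so enolisation at C3 does no harm.

Step 7
Reactants: 13 methyl (1R,2S,3R)-2-(3,5-dihydroxyphenyl)-5,7-dihydroxy-1-(4-hydroxyphenyl)indane-3-carboxylate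
Product: 14 methyl (1R,2S,3R)-2-[3,5-bis(tert-butyldimethylsilyloxy)phenyl]-5,7-bis(tert-butyldimethylsilyloxy)-1-[4-(tert-butyldimethylsilyloxy)phenyl]indane-3-carboxylate
Conditions: TBSCl, imidazole, DMF, rt → 40 °C
Reagents that add atoms: tert-butyldimethylsilyl chloride, CC(C)(C)[Si](C)(C)Cl
Why: Imidazole-promoted silylation of the five phenols; the silyl ethers tolerate the organomagnesium, organolithium and borane steps and are the only masks that can later leave without acid.

Step 8
Reactants: 14 methyl (1R,2S,3R)-2-[3,5-bis(tert-butyldimethylsilyloxy)phenyl]-5,7-bis(tert-butyldimethylsilyloxy)-1-[4-(tert-butyldimethylsilyloxy)phenyl]indane-3-carboxylate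
Product: 15 (1R,2S,3R)-2-[3,5-bis(tert-butyldimethylsilyloxy)phenyl]-5,7-bis(tert-butyldimethylsilyloxy)-1-[4-(tert-butyldimethylsilyloxy)phenyl]-N-methoxy-N-methylindane-3-carboxamide
Conditions: MeNHOMe·HCl, i-PrMgCl, THF, −20 → 0 °C
Reagents that add atoms: N,O-dimethylhydroxylamine hydrochloride, CNOC.Cl
Why: Weinreb amide formation by attack of the chloromagnesium amide on the ester; any enolisation at C3 returns the trans isomer on quenching.

Step 9
Reactants: 15 (1R,2S,3R)-2-[3,5-bis(tert-butyldimethylsilyloxy)phenyl]-5,7-bis(tert-butyldimethylsilyloxy)-1-[4-(tert-butyldimethylsilyloxy)phenyl]-N-methoxy-N-methylindane-3-carboxamide; 16 (4-bromophenoxy)(tert-butyl)dimethylsilane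
Product: 18 {(1R,2S,3R)-2-[3,5-bis(tert-butyldimethylsilyloxy)phenyl]-5,7-bis(tert-butyldimethylsilyloxy)-1-[4-(tert-butyldimethylsilyloxy)phenyl]indan-3-yl}[4-(tert-butyldimethylsilyloxy)phenyl]methanone, via aryllithium 17 (not isolated)
Conditions: 16, n-BuLi, THF, −78 °C; then 15, −78 → −20 °C; aq. NH4Cl
Reagents that add atoms: none
Why: Bromine–lithium exchange gives 17, which adds to the Weinreb amide; the chelated tetrahedral intermediate collapses to the ketone only on work-up, so a second addition is excluded, and the low temperature favours addition over deprotonation at C3.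

Step 10
Reactants: 18 {(1R,2S,3R)-2-[3,5-bis(tert-butyldimethylsilyloxy)phenyl]-5,7-bis(tert-butyldimethylsilyloxy)-1-[4-(tert-butyldimethylsilyloxy)phenyl]indan-3-yl}[4-(tert-butyldimethylsilyloxy)phenyl]methanone
Product: 19 (R)-{(1R,2S,3R)-2-[3,5-bis(tert-butyldimethylsilyloxy)phenyl]-5,7-bis(tert-butyldimethylsilyloxy)-1-[4-(tert-butyldimethylsilyloxy)phenyl]indan-3-yl}[4-(tert-butyldimethylsilyloxy)phenyl]methanol
Conditions: Me-CBS (as the single enantiomer that gives 19), BH3·SMe2, toluene/THF, −20 °C; MeOH
Reagents that add atoms: none
Why: Corey–Bakshi–Shibata reduction; the ketone should bind to the catalyst boron with the aryl ring in the role of the large group, and with the appropriate catalyst enantiomer the nitrogen-bound borane then delivers hydride to the face that gives the R carbinol, so C8 is set by the reagent.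

Step 11
Reactants: 19 (R)-{(1R,2S,3R)-2-[3,5-bis(tert-butyldimethylsilyloxy)phenyl]-5,7-bis(tert-butyldimethylsilyloxy)-1-[4-(tert-butyldimethylsilyloxy)phenyl]indan-3-yl}[4-(tert-butyldimethylsilyloxy)phenyl]methanol
Product: 20 (1R,2S,3R)-2-(3,5-dihydroxyphenyl)-3-[(R)-hydroxy(4-hydroxyphenyl)methyl]-1-(4-hydroxyphenyl)indane-5,7-diol
Conditions: TBAF, AcOH, THF (degassed), 0 °C → rt
Reagents that add atoms: none
Why: Fluoride cleavage of the six aryl silyl ethers; acetic acid protonates each phenoxide as it forms, so the para-hydroxybenzylic C8 carbinol is not driven towards a quinone methide, and no acid strong enough to ionise C8 is present.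

## Compound list

1 | methyl (3,5-dimethoxyphenyl)acetate | COC(=O)Cc1cc(OC)cc(OC)c1 | starting material
2 | methyl (2-formyl-3,5-dimethoxyphenyl)acetate | COC(=O)Cc1cc(OC)cc(OC)c1C=O | intermediate
3 | 2,6-di-tert-butylphenol | CC(C)(C)c1cccc(c1O)C(C)(C)C | starting material
4 | methyl {2-[(3,5-di-tert-butyl-4-hydroxyphenyl)(piperidin-1-yl)methyl]-3,5-dimethoxyphenyl}acetate (racemic Mannich base) | COC(=O)Cc1cc(OC)cc(OC)c1C(N1CCCCC1)c1cc(C(C)(C)C)c(O)c(C(C)(C)C)c1 | intermediate (not isolated)
5 | methyl {2-[(3,5-di-tert-butyl-4-oxocyclohexa-2,5-dien-1-ylidene)methyl]-3,5-dimethoxyphenyl}acetate | COC(=O)Cc1cc(OC)cc(OC)c1C=C1C=C(C(C)(C)C)C(=O)C(C(C)(C)C)=C1 | intermediate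
6 | 3,5-dimethoxybenzyl bromide | COc1cc(CBr)cc(OC)c1 | starting material
7 | (1R,4R,5R)-4,7,7-trimethyl-6-thiabicyclo[3.2.1]octane (isothiocineole) | C[C@@H]1CC[C@@H]2C[C@H]1SC2(C)C | starting material
8 | (1R,4R,5R)-6-(3,5-dimethoxybenzyl)-4,7,7-trimethyl-6-thiabicyclo[3.2.1]octan-6-ium trifluoromethanesulfonate (benzyl group on the exo lone pair of sulfur) | C[C@@H]1CC[C@@H]2C[C@H]1[S@@+](Cc1cc(OC)cc(OC)c1)C2(C)C.[O-]S(=O)(=O)C(F)(F)F | intermediate
9 | (3,5-dimethoxyphenyl)[(1R,4R,5R)-4,7,7-trimethyl-6-thiabicyclo[3.2.1]octan-6-ium-6-yl]methanide (sulfonium ylide) | C[C@@H]1CC[C@@H]2C[C@H]1[S@@+]([CH-]c1cc(OC)cc(OC)c1)C2(C)C | intermediate (not isolated)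
10 | (1R,2S)-5,7-di-tert-butyl-1-[2,4-dimethoxy-6-(2-methoxy-2-oxoethyl)phenyl]-2-(3,5-dimethoxyphenyl)spiro[2.5]octa-4,7-dien-6-one (aryl groups trans) | CC(C)(C)C1=CC2(C=C(C(C)(C)C)C1=O)[C@H](c1c(CC(=O)OC)cc(OC)cc1OC)[C@H]2c1cc(OC)cc(OC)c1 | intermediate (not isolated)
11 | methyl (1R,2S,3R)-1-(3,5-di-tert-butyl-4-hydroxyphenyl)-2-(3,5-dimethoxyphenyl)-5,7-dimethoxyindane-3-carboxylate | CC(C)(C)c1cc(cc(C(C)(C)C)c1O)[C@@H]1c2c(OC)cc(OC)cc2[C@H](C(=O)OC)[C@H]1c1cc(OC)cc(OC)c1 | intermediate
12 | methyl (1R,2S,3R)-2-(3,5-dimethoxyphenyl)-1-(4-hydroxyphenyl)-5,7-dimethoxyindane-3-carboxylate | Oc1ccc(cc1)[C@@H]1c2c(OC)cc(OC)cc2[C@H](C(=O)OC)[C@H]1c1cc(OC)cc(OC)c1 | intermediate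
13 | methyl (1R,2S,3R)-2-(3,5-dihydroxyphenyl)-5,7-dihydroxy-1-(4-hydroxyphenyl)indane-3-carboxylate | Oc1ccc(cc1)[C@@H]1c2c(O)cc(O)cc2[C@H](C(=O)OC)[C@H]1c1cc(O)cc(O)c1 | intermediate
14 | methyl (1R,2S,3R)-2-[3,5-bis(tert-butyldimethylsilyloxy)phenyl]-5,7-bis(tert-butyldimethylsilyloxy)-1-[4-(tert-butyldimethylsilyloxy)phenyl]indane-3-carboxylate | CC(C)(C)[Si](C)(C)Oc1ccc(cc1)[C@@H]1c2c(O[Si](C)(C)C(C)(C)C)cc(O[Si](C)(C)C(C)(C)C)cc2[C@H](C(=O)OC)[C@H]1c1cc(O[Si](C)(C)C(C)(C)C)cc(O[Si](C)(C)C(C)(C)C)c1 | intermediate
15 | (1R,2S,3R)-2-[3,5-bis(tert-butyldimethylsilyloxy)phenyl]-5,7-bis(tert-butyldimethylsilyloxy)-1-[4-(tert-butyldimethylsilyloxy)phenyl]-N-methoxy-N-methylindane-3-carboxamide | CC(C)(C)[Si](C)(C)Oc1ccc(cc1)[C@@H]1c2c(O[Si](C)(C)C(C)(C)C)cc(O[Si](C)(C)C(C)(C)C)cc2[C@H](C(=O)N(C)OC)[C@H]1c1cc(O[Si](C)(C)C(C)(C)C)cc(O[Si](C)(C)C(C)(C)C)c1 | intermediate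
16 | (4-bromophenoxy)(tert-butyl)dimethylsilane | CC(C)(C)[Si](C)(C)Oc1ccc(Br)cc1 | starting material
17 | [4-(tert-butyldimethylsilyloxy)phenyl]lithium | [Li]c1ccc(O[Si](C)(C)C(C)(C)C)cc1 | intermediate (not isolated)
18 | {(1R,2S,3R)-2-[3,5-bis(tert-butyldimethylsilyloxy)phenyl]-5,7-bis(tert-butyldimethylsilyloxy)-1-[4-(tert-butyldimethylsilyloxy)phenyl]indan-3-yl}[4-(tert-butyldimethylsilyloxy)phenyl]methanone | CC(C)(C)[Si](C)(C)Oc1ccc(cc1)[C@@H]1c2c(O[Si](C)(C)C(C)(C)C)cc(O[Si](C)(C)C(C)(C)C)cc2[C@H](C(=O)c2ccc(O[Si](C)(C)C(C)(C)C)cc2)[C@H]1c1cc(O[Si](C)(C)C(C)(C)C)cc(O[Si](C)(C)C(C)(C)C)c1 | intermediate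
19 | (R)-{(1R,2S,3R)-2-[3,5-bis(tert-butyldimethylsilyloxy)phenyl]-5,7-bis(tert-butyldimethylsilyloxy)-1-[4-(tert-butyldimethylsilyloxy)phenyl]indan-3-yl}[4-(tert-butyldimethylsilyloxy)phenyl]methanol | CC(C)(C)[Si](C)(C)Oc1ccc(cc1)[C@@H]1c2c(O[Si](C)(C)C(C)(C)C)cc(O[Si](C)(C)C(C)(C)C)cc2[C@H]([C@@H](O)c2ccc(O[Si](C)(C)C(C)(C)C)cc2)[C@H]1c1cc(O[Si](C)(C)C(C)(C)C)cc(O[Si](C)(C)C(C)(C)C)c1 | intermediate
20 | (1R,2S,3R)-2-(3,5-dihydroxyphenyl)-3-[(R)-hydroxy(4-hydroxyphenyl)methyl]-1-(4-hydroxyphenyl)indane-5,7-diol (CNP0214825.1) | Oc1ccc([C@@H]2c3c(O)cc(O)cc3[C@H]([C@@H](O)c3ccc(O)cc3)[C@H]2c2cc(O)cc(O)c2)cc1 | target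

## Step count and least certain steps

Total step count: 11. Longest linear sequence: 10 steps (steps 1, 2 and 4 to 11, from 1 to 20); step 3 is the only branch.

**Step 4 (key step).**
- **What may go wrong.** The opening of 10 by the ester enolate may be slow, because the enolate cannot reach C2 along the ideal backside line. Heterolysis of the C1–spiro bond of 10, which the electron-rich ring A promotes, would then compete and lead to aryl migration or elimination. In addition, the bulky ylide may add slowly to the hindered, electron-rich quinone methide, and the C1/C2 relation would erode if direct sulfonium displacement by the enolate took part.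
- **Fallback.** It sets out from 5, with 1 as the source of the aldehyde, and comes back at 11. It forms the same two bonds one after the other by a different mechanism.
  - Reduction of 1 with i-Bu2AlH at −78 °C would give (3,5-dimethoxyphenyl)acetaldehyde F1.
  - Enamine-catalysed 1,6-addition of F1 to 5 with α,α-diphenylprolinol trimethylsilyl ether would give the aldehyde adduct F2. The catalyst fixes the aldehyde α-carbon C2, the two diastereomers that differ at C1 are separated, and the catalyst enantiomer is chosen so that the isomer carried on has 1R.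
  - Decarbonylation with catalytic [Rh(dppp)2]Cl (dppp = 1,3-bis(diphenylphosphino)propane) in refluxing xylene removes the formyl group, and with it the C2 centre, and gives the triarylethane F3.
  - Diazo transfer with p-ABSA and DBU gives the aryldiazoacetate F4.
  - Rh2(OAc)4 then generates the carbene at C3, which should insert into the benzylic C2–H bond in a 1,5 sense. The indane is expected with the C2 aryl group anti to the C1 aryl group, and brief treatment with DBU equilibrates C3 to give 11.

**Step 2.**
- **What may go wrong.** Condensation at the doubly ortho-substituted, electron-rich aldehyde may be incomplete, and piperidine may attack the ester at reflux.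
- **Fallback.** It sets out from 1 and comes back at 5. Friedel–Crafts benzylation of 1 with 3,5-di-tert-butyl-4-hydroxybenzyl alcohol (catalytic TfOH, CH2Cl2) would give methyl [2-(3,5-di-tert-butyl-4-hydroxybenzyl)-3,5-dimethoxyphenyl]acetate F5, after removal of any isomer substituted between the methoxy groups. Oxidation of the 4-benzylphenol with Ag2O should then give 5.

**Step 9.**
- **What may go wrong.** The aryllithium may deprotonate C3 (benzylic and α to the amide) instead of adding, and addition at the crowded carbonyl may be slow, so that 15 is returned.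
- **Fallback.** It sets out from 14 and comes back at 18. i-Bu2AlH at −78 °C would reduce 14 to the aldehyde (1R,2S,3R)-2-[3,5-bis(tert-butyldimethylsilyloxy)phenyl]-5,7-bis(tert-butyldimethylsilyloxy)-1-[4-(tert-butyldimethylsilyloxy)phenyl]indane-3-carbaldehyde F6. Aryllithium 17 should add to F6 much faster than it enolises it, giving the carbinol as a mixture of C8 epimers F7. Dess–Martin oxidation of F7 would give 18.

**Step 10.**
- **What may go wrong.** Facial selectivity may be poor: the bulky indanyl group may compete with the aryl ring for the role of the large group in the catalyst, and the C3 centre may impose an opposing bias.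
- **Fallback.** It sets out from 18 and comes back at 19. Reduction with NaBH4 in THF/EtOH under substrate control would give 19 together with its 8S epimer F8. The two silyl ethers are separated by chromatography, and F8 is returned to 18 by Dess–Martin oxidation and reduced again.

## Further compounds

F1 | step 4 | (3,5-dimethoxyphenyl)acetaldehyde | O=CCc1cc(OC)cc(OC)c1
F2 | step 4 | methyl {2-[(1R)-1-(3,5-di-tert-butyl-4-hydroxyphenyl)-2-(3,5-dimethoxyphenyl)-3-oxopropyl]-3,5-dimethoxyphenyl}acetate (C2 left open, it is removed in the next operation) | COC(=O)Cc1cc(OC)cc(OC)c1[C@H](C(C=O)c1cc(OC)cc(OC)c1)c1cc(C(C)(C)C)c(O)c(C(C)(C)C)c1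
F3 | step 4 | methyl {2-[(1R)-1-(3,5-di-tert-butyl-4-hydroxyphenyl)-2-(3,5-dimethoxyphenyl)ethyl]-3,5-dimethoxyphenyl}acetate | COC(=O)Cc1cc(OC)cc(OC)c1[C@H](Cc1cc(OC)cc(OC)c1)c1cc(C(C)(C)C)c(O)c(C(C)(C)C)c1
F4 | step 4 | methyl diazo{2-[(1R)-1-(3,5-di-tert-butyl-4-hydroxyphenyl)-2-(3,5-dimethoxyphenyl)ethyl]-3,5-dimethoxyphenyl}acetate | COC(=O)C(=[N+]=[N-])c1cc(OC)cc(OC)c1[C@H](Cc1cc(OC)cc(OC)c1)c1cc(C(C)(C)C)c(O)c(C(C)(C)C)c1
F5 | step 2 | methyl [2-(3,5-di-tert-butyl-4-hydroxybenzyl)-3,5-dimethoxyphenyl]acetate | COC(=O)Cc1cc(OC)cc(OC)c1Cc1cc(C(C)(C)C)c(O)c(C(C)(C)C)c1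
F6 | step 9 | (1R,2S,3R)-2-[3,5-bis(tert-butyldimethylsilyloxy)phenyl]-5,7-bis(tert-butyldimethylsilyloxy)-1-[4-(tert-butyldimethylsilyloxy)phenyl]indane-3-carbaldehyde | CC(C)(C)[Si](C)(C)Oc1ccc(cc1)[C@@H]1c2c(O[Si](C)(C)C(C)(C)C)cc(O[Si](C)(C)C(C)(C)C)cc2[C@H](C=O)[C@H]1c1cc(O[Si](C)(C)C(C)(C)C)cc(O[Si](C)(C)C(C)(C)C)c1
F7 | step 9 | {(1R,2S,3R)-2-[3,5-bis(tert-butyldimethylsilyloxy)phenyl]-5,7-bis(tert-butyldimethylsilyloxy)-1-[4-(tert-butyldimethylsilyloxy)phenyl]indan-3-yl}[4-(tert-butyldimethylsilyloxy)phenyl]methanol, mixture of C8 epimers | CC(C)(C)[Si](C)(C)Oc1ccc(cc1)[C@@H]1c2c(O[Si](C)(C)C(C)(C)C)cc(O[Si](C)(C)C(C)(C)C)cc2[C@H](C(O)c2ccc(O[Si](C)(C)C(C)(C)C)cc2)[C@H]1c1cc(O[Si](C)(C)C(C)(C)C)cc(O[Si](C)(C)C(C)(C)C)c1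
F8 | step 10 | (S)-{(1R,2S,3R)-2-[3,5-bis(tert-butyldimethylsilyloxy)phenyl]-5,7-bis(tert-butyldimethylsilyloxy)-1-[4-(tert-butyldimethylsilyloxy)phenyl]indan-3-yl}[4-(tert-butyldimethylsilyloxy)phenyl]methanol (C8 epimer of 19) | CC(C)(C)[Si](C)(C)Oc1ccc(cc1)[C@@H]1c2c(O[Si](C)(C)C(C)(C)C)cc(O[Si](C)(C)C(C)(C)C)cc2[C@H]([C@H](O)c2ccc(O[Si](C)(C)C(C)(C)C)cc2)[C@H]1c1cc(O[Si](C)(C)C(C)(C)C)cc(O[Si](C)(C)C(C)(C)C)c1
A1 | alternative 1 | trans-2-bromo-5-(3,5-dimethoxyphenyl)-4-[(tert-butyldimethylsilyloxy)(4-methoxyphenyl)methyl]cyclopent-2-enone, side-chain centres as in the target | O=C1C(Br)=C[C@H]([C@@H](O[Si](C)(C)C(C)(C)C)c2ccc(OC)cc2)[C@H]1c1cc(OC)cc(OC)c1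
A2 | alternative 1 | 1-methoxy-1,3-bis(trimethylsilyloxy)buta-1,3-diene | COC(O[Si](C)(C)C)=CC(=C)O[Si](C)(C)C
A3 | alternative 1 | trans-2-(3,5-dimethoxyphenyl)-5,7-dihydroxy-3-[(tert-butyldimethylsilyloxy)(4-methoxyphenyl)methyl]indan-1-one | O=C1c2c(O)cc(O)cc2[C@H]([C@@H](O[Si](C)(C)C(C)(C)C)c2ccc(OC)cc2)[C@H]1c1cc(OC)cc(OC)c1
A4 | alternative 2 | 5,7-dimethoxy-3-[(tert-butyldimethylsilyloxy)(4-methoxyphenyl)methyl]indene in the target numbering (C1=C2 double bond, sp3 carbon C3), C3 and C8 as in the target | COc1cc(OC)c2C=C[C@@H]([C@@H](O[Si](C)(C)C(C)(C)C)c3ccc(OC)cc3)c2c1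
A5 | alternative 2 | 3,5-dimethoxybenzenediazonium tetrafluoroborate | COc1cc(cc(OC)c1)[N+]#N.F[B-](F)(F)F
A6 | alternative 2 | [Ru(bpy)3]Cl2 | [Ru+2].[Cl-].[Cl-].c1ccc(nc1)-c1ccccn1.c1ccc(nc1)-c1ccccn1.c1ccc(nc1)-c1ccccn1
A7 | alternative 2 | anisole | COc1ccccc1
A8 | alternative 2 | C8 tert-butyldimethylsilyl ether of the target hexamethyl ether | COc1ccc([C@@H]2c3c(OC)cc(OC)cc3[C@H]([C@@H](O[Si](C)(C)C(C)(C)C)c3ccc(OC)cc3)[C@H]2c2cc(OC)cc(OC)c2)cc1
A9 | alternative 3 | 3,5-dimethoxy-2-[(1R,2R,3E)-2-(3,5-dimethoxyphenyl)-1-(4-methoxyphenyl)-4-(4,4,5,5-tetramethyl-1,3,2-dioxaborolan-2-yl)but-3-enyl]phenyl trifluoromethanesulfonate | COc1ccc(cc1)[C@H](c1c(OC)cc(OC)cc1OS(=O)(=O)C(F)(F)F)[C@@H](/C=C/B1OC(C)(C)C(C)(C)O1)c1cc(OC)cc(OC)c1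
A10 | alternative 3 | 4-methoxyphenyllithium | [Li]c1ccc(OC)cc1
A11 | alternative 3 | Pd(OAc)2 | CC(=O)[O-].CC(=O)[O-].[Pd+2]
A12 | alternative 3 | C8 pinacol boronate of the indane hexamethyl ether (boron in the place of the C8 hydroxyl) | COc1ccc([C@@H]2c3c(OC)cc(OC)cc3[C@H]([C@@H](B3OC(C)(C)C(C)(C)O3)c3ccc(OC)cc3)[C@H]2c2cc(OC)cc(OC)c2)cc1
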